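The numbers in the tables were generated by integration for an exercise; noise was put on by code.

The Z left over is your clock: each half-life of Z halves it, so at the bench you count half-lives up to the stop time.

| flask | Z | X | temperature | remark | time |
|---|---|---|---|---|---|
| Saturday's | 10 mM | 34 mM | 30 °C | run made earlier |  |
| Thursday's | 10 mM | 75 mM | 50 °C | run made earlier |  |
| alpha | 10 mM | 50.0 mM | 50 °C |  | 2.0 h |
| delta | 10 mM | 50.0 mM | 65 °C |  | 2.0 h |
| epsilon | 10 mM | 50.0 mM | 35 °C |  | 2.0 h |

Saturday's run (percent of the Z charged)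

| time / h | L / % | Z / % |
|---|---|---|
| 0.333 | 1.4 | 82.2 |
| 0.667 | 6.1 | 69.6 |
| 1.00 | 11.0 | 55.4 |
| 2.50 | 30.2 | 18.6 |
| 4.00 | 37.2 | 10.0 |

Thursday's run (percent of the Z charged)

| time / min | L / % | Z / % |
|---|---|---|
| 8.00 | 16.8 | 40.1 |
| 25.0 | 38.9 | 6.9 |
| 40.0 | 40.8 | 3.4 |
| 60.0 | 37.9 | 2.5 |
| 90.0 | 32.3 | 4.2 |

(standard deviation of a reading: 1 percentage point)

1. the flask with the highest amount of L, in percent of the Z charged ("all alike" if they lie within 1.5 percentage points) (alpha / delta / epsilon / all alike)
2. final L, as a percentage of the Z charged, in alpha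
3. final L, as a percentage of the Z charged, in delta
4. final L, as a percentage of the Z charged, in epsilon

- a reading or a percentage of L counts all its forms, free or not
- a reading of Z is of its free form alone

Saturday's reading at 1.00 h leaves 55.4% of Z, so its pseudo-first-order rate constant reads 0.591 h⁻¹. Thursday's flask leaves 40.1% at 8.00 min, which reads 6.85 h⁻¹. I assume the rate is proportional to c_X. Per unit of c_X, the constants then differ by a factor of 5.26 between 30 °C and 50 °C, and I spread that factor evenly on a logarithmic scale of temperature.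

The rule holds at the end of Saturday's run: a count of 3.41 leaves 9.42%, the reading is 10.0%, and L is still rising at 37.2%. Thursday's run shows the border. At 40.0 min its count of 6.59 leaves 1.04%, but the reading is 3.4%, 3.27 times that. L reads 40.8% there and 32.3% at 90.0 min.

The half-life count, the stop time over the half-life of Z at that c_X and temperature, is 3.80 for epsilon, 13.2 for alpha and 45.8 for delta. My reckoning puts epsilon first, since its count is lower than Thursday's at 40.0 min and close to Saturday's at its end. Alpha and delta have higher counts than Thursday's at that time, and delta's count is higher than alpha's, so I put delta last, without a figure.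

The forecast also names epsilon, with 36% there, 33% in alpha and 13% in delta: “Delta peaks early, then L decays quickly”.

    Z + X → G + D (k = 20.0 M⁻¹ h⁻¹, Ea = 66.0 kJ mol⁻¹)
    G ⇌ L (K = 2.70, k = 1.90 h⁻¹, Ea = 85.0 kJ mol⁻¹, ΔH = −13.0 kJ mol⁻¹)
    G ⇌ Q (K = 35.0, k = 0.920 h⁻¹, Ea = 83.0 kJ mol⁻¹, ΔH = −41.0 kJ mol⁻¹)
    Z + L ⇌ E, settled at all times (K = 3200 M⁻¹, ΔH = 13.0 kJ mol⁻¹)
    J ⇌ L, rate k5*(cs5 - [L]) while solid is left; crystals form when [L] > cs5 (solubility = 3.70 mM, k = 19.0 h⁻¹)
    (constants at 35 °C)

The flasks give 38.0% in epsilon, 31.7% in alpha and 19.6% in delta, so epsilon leads and the forecast's delta lies 6.6 percentage points low; after 20.0 h, delta still holds 15.4% of L. Epsilon's count left 7.20% of Z by reckoning, and that flask holds 8.1% unbound. Run epsilon at 10 °C instead: extrapolating the same way gives a count of 0.476 and 71.9% of Z left. That neighbour holds 80.2% of Z, 15.5% of G and 1.74% of L.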